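**Plan**

- Retrosynthetic cuts, in order: the C5'–alkenyl bond (Heck reaction), the C2–C3 bond of ring C (carbene C–H insertion), the C4–C4a bond joining ring A to the carbonyl carbon (aryl-metal addition to an arylacetaldehyde), and a one-carbon homologation on ring B.
- Enabling feature: C2 of pyranone ring C is a CH bonded only to O1 and C3. It can therefore be supplied by the OCH2O carbon of the MOM ether on the ring-A oxygen that becomes O1. Loss of methanol after closure gives the aromatic pyranone without an oxidant.
- Forward order: ring B is built from 5-bromovanillin and homologated to an arylacetaldehyde, and MOM-protected phloroglucinol (ring A) is joined at C4. Oxidation and diazo transfer prepare C3, ring C closes at C2–C3, acid aromatises ring C and frees the phenols, and the side chain is attached last.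
- Stereochemistry: the target has no stereocentre. The E double bond comes from syn-insertion and syn-β-hydride elimination in the Heck step. The stereocentres of the epoxide, the carbinol and the 2-methoxyisoflavanone are transient, racemic and erased.

Key step: step 10

Remark: the racemic intermediates (and the cis/trans mixture after ring closure) are carried forward unresolved, since the target is achiral.

**Step 1**
Reactants: 1 5-bromovanillin (3-bromo-4-hydroxy-5-methoxybenzaldehyde)
Product: 2 3-bromo-4,5-dihydroxybenzaldehyde
Conditions: BBr3, CH2Cl2, −78 °C → rt; H2O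
Reagents that add atoms: none
Why: Lewis-acid aryl methyl ether cleavage, in which BBr3 binds the ether oxygen next to the borylated phenol and bromide removes the methyl group by SN2, with aldehyde and aryl bromide untouched at low temperature.

**Step 2**
Reactants: 2 3-bromo-4,5-dihydroxybenzaldehyde
Product: 3 3-bromo-5-hydroxy-4-methoxybenzaldehyde
Conditions: MeI, Li2CO3, DMF, 40 °C
Reagents that add atoms: iodomethane, CI
Why: Regioselective Williamson ether synthesis, in which the weak base ionises only the more acidic 4-OH (para to the formyl group, ortho to bromine), so mono-methylation should occur there as it does for 3,4-dihydroxybenzaldehydes in general.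

**Step 3**
Reactants: 3 3-bromo-5-hydroxy-4-methoxybenzaldehyde
Product: 4 3-bromo-4-methoxy-5-(methoxymethoxy)benzaldehyde
Conditions: MOMCl, i-Pr2NEt, CH2Cl2, 0 °C → rt
Reagents that add atoms: chloromethyl methyl ether, COCCl
Why: Standard O-alkylation of a phenol to its MOM ether, chosen so that this group leaves together with the ring-A MOM groups in step 11.

**Step 4**
Reactants: 4 3-bromo-4-methoxy-5-(methoxymethoxy)benzaldehyde
Product: 5 2-[3-bromo-4-methoxy-5-(methoxymethoxy)phenyl]oxirane (racemic)
Conditions: Me3S+ I−, KOt-Bu, DMSO/THF, 0 °C → rt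
Reagents that add atoms: trimethylsulfonium iodide, C[S+](C)C.[I-]
Why: Corey–Chaykovsky epoxidation of a non-enolisable aryl aldehyde by dimethylsulfonium methylide under purely basic conditions that MOM ether and aryl bromide tolerate; the new stereocentre is racemic and is lost in step 5.

**Step 5**
Reactants: 5 2-[3-bromo-4-methoxy-5-(methoxymethoxy)phenyl]oxirane
Product: 6 [3-bromo-4-methoxy-5-(methoxymethoxy)phenyl]acetaldehyde
Conditions: InCl3 (10 mol %), THF, rt; used crude at once
Reagents that add atoms: none
Why: Meinwald rearrangement, in which the Lewis acid opens the aryl oxirane at the benzylic carbon and a 1,2-hydride shift gives the arylacetaldehyde, with a catalytic amount of a mild Lewis acid in THF expected to spare the aryl MOM ether.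

**Step 6**
Reactants: 7 phloroglucinol
Product: 8 1,3,5-tris(methoxymethoxy)benzene
Conditions: NaH, MOMCl, DMF, 0 °C → rt
Reagents that add atoms: chloromethyl methyl ether, COCCl
Why: Threefold Williamson O-alkylation of the triphenoxide, giving a symmetrical arene whose MOM groups serve as ortho-metalation directors, protecting groups and the later source of C2.

**Step 7**
Reactants: 8 1,3,5-tris(methoxymethoxy)benzene; 6 [3-bromo-4-methoxy-5-(methoxymethoxy)phenyl]acetaldehyde
Product: 11 racemic 2-[3-bromo-4-methoxy-5-(methoxymethoxy)phenyl]-1-[2,4,6-tris(methoxymethoxy)phenyl]ethan-1-ol, via aryllithium 9 (not isolated), via arylcerium dichloride 10 (not isolated)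
Conditions: n-BuLi (slightly less than 8), THF, 0 °C; CeCl3, −78 °C; then 6, −78 °C; H2O
Reagents that add atoms: none
Why: Directed ortho-metalation between two MOM ethers, then transmetalation to the weakly basic organocerium reagent and 1,2-addition to the aldehyde, which should suppress both enolisation of the arylacetaldehyde and bromine–metal exchange; the carbinol centre is racemic and is removed in step 8.

**Step 8**
Reactants: 11 2-[3-bromo-4-methoxy-5-(methoxymethoxy)phenyl]-1-[2,4,6-tris(methoxymethoxy)phenyl]ethan-1-ol
Product: 12 2-[3-bromo-4-methoxy-5-(methoxymethoxy)phenyl]-1-[2,4,6-tris(methoxymethoxy)phenyl]ethan-1-one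
Conditions: Dess–Martin periodinane, pyridine, CH2Cl2, 0 °C → rt
Reagents that add atoms: none
Why: Dess–Martin oxidation of a hindered benzylic secondary alcohol under buffered, near-neutral conditions that leave the four MOM ethers intact.

**Step 9**
Reactants: 12 2-[3-bromo-4-methoxy-5-(methoxymethoxy)phenyl]-1-[2,4,6-tris(methoxymethoxy)phenyl]ethan-1-one
Product: 13 2-[3-bromo-4-methoxy-5-(methoxymethoxy)phenyl]-2-diazo-1-[2,4,6-tris(methoxymethoxy)phenyl]ethan-1-one
Conditions: p-ABSA, DBU, MeCN, 0 °C → rt
Reagents that add atoms: 4-acetamidobenzenesulfonyl azide, CC(=O)Nc1ccc(cc1)S(=O)(=O)N=[N+]=[N-]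
Why: Regitz diazo transfer to the methylene of a deoxybenzoin, which is acidified by both the ketone and ring B, as is routine for aryl benzyl ketones.

**Step 10**
Reactants: 13 2-[3-bromo-4-methoxy-5-(methoxymethoxy)phenyl]-2-diazo-1-[2,4,6-tris(methoxymethoxy)phenyl]ethan-1-one
Product: 14 3-[3-bromo-4-methoxy-5-(methoxymethoxy)phenyl]-2-methoxy-5,7-bis(methoxymethoxy)chroman-4-one (cis/trans mixture of racemates)
Conditions: Rh2(OAc)4 (2 mol %), CH2Cl2, 4 Å MS, slow addition of 13 at high dilution, rt → 40 °C; filtered and taken on crude
Reagents that add atoms: none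
Why: Proposed new method: Rh2(OAc)4 expels N2 from 13 to give a donor–acceptor rhodium carbene at C3 (ring B as donor, the C4 ketone as acceptor), which takes up a hydridic hydrogen of an ortho OCH2O group through a three-centre C–H insertion transition state and so forms the C2–C3 bond. The closest known reaction types are the dirhodium-catalysed 1,6 C–H insertion of ortho-alkoxyaryl diazoketones that gives chroman-4-ones and the insertion of aryl-substituted donor–acceptor carbenes into C–H bonds next to ether oxygen; insertion into the methylene of a MOM ether to give a 2-methoxyisoflavanone has not been shown. Ring C is closed as a six-membered ring by a formal 1,6-insertion, the carbene carbon C3 bonding to the carbon that becomes C2 along the chain C3–C4–C4a–C8a–O1–C2. C2 and C3 become stereocentres with no control beyond the substrate, and a cis/trans mixture is accepted because both centres are erased in step 11. The step needs C–H insertion to win over carbene attack on the aryl ether oxygen (five-membered oxonium ylide, then 1,2-shift to a benzofuran-3-one), Wolff rearrangement and carbene dimerisation. In its favour are the low electrophilicity of the donor–acceptor carbene, the weak nucleophilicity of an aryl oxygen conjugated to the acyl-bearing ring, the C–H bond flanked by two oxygens, the two equivalent ortho MOM groups held near C3 by the twisted 2,6-disubstituted aryl ketone, and slow addition at high dilution.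

**Step 11**
Reactants: 14 3-[3-bromo-4-methoxy-5-(methoxymethoxy)phenyl]-2-methoxy-5,7-bis(methoxymethoxy)chroman-4-one
Product: 15 3-(3-bromo-5-hydroxy-4-methoxyphenyl)-5,7-dihydroxy-4H-chromen-4-one
Conditions: HCl (3 M in MeOH), 50 °C
Reagents that add atoms: none
Why: Acid-catalysed acetal chemistry, in which the C2 acetal ionises to an oxocarbenium ion that loses H3 (E1 elimination of methanol) to give the chromen-4-one, while acetal exchange with methanol removes the three MOM groups and traps the formaldehyde unit as dimethoxymethane.

**Step 12**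
Reactants: 15 3-(3-bromo-5-hydroxy-4-methoxyphenyl)-5,7-dihydroxy-4H-chromen-4-one; 16 2-methylbut-3-en-2-ol
Product: 17 5,7-dihydroxy-3-{3-hydroxy-5-[(E)-3-hydroxy-3-methylbut-1-en-1-yl]-4-methoxyphenyl}-4H-chromen-4-one (target)
Conditions: Pd(OAc)2 (5 mol %), P(o-tol)3 (15 mol %), Et3N, DMF, 100 °C; pH 6 buffer work-up
Reagents that add atoms: none
Why: Mizoroki–Heck reaction, in which zerovalent palladium adds oxidatively to the aryl bromide, the terminal alkene inserts syn at its CH2 carbon and syn-β-hydride elimination gives the E alkene (the tertiary carbinol has no hydrogen for isomerisation to a ketone), bromophenols being competent substrates with P(o-tol)3 and an amine base.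

**Compound list**

1 | 5-bromovanillin (3-bromo-4-hydroxy-5-methoxybenzaldehyde) | COc1cc(C=O)cc(Br)c1O | starting material
2 | 3-bromo-4,5-dihydroxybenzaldehyde | O=Cc1cc(O)c(O)c(Br)c1 | intermediate
3 | 3-bromo-5-hydroxy-4-methoxybenzaldehyde | COc1c(O)cc(C=O)cc1Br | intermediate
4 | 3-bromo-4-methoxy-5-(methoxymethoxy)benzaldehyde | COCOc1cc(C=O)cc(Br)c1OC | intermediate
5 | 2-[3-bromo-4-methoxy-5-(methoxymethoxy)phenyl]oxirane, racemic | COCOc1cc(C2CO2)cc(Br)c1OC | intermediate
6 | [3-bromo-4-methoxy-5-(methoxymethoxy)phenyl]acetaldehyde | COCOc1cc(CC=O)cc(Br)c1OC | intermediate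
7 | phloroglucinol (benzene-1,3,5-triol) | Oc1cc(O)cc(O)c1 | starting material
8 | 1,3,5-tris(methoxymethoxy)benzene | COCOc1cc(OCOC)cc(OCOC)c1 | intermediate
9 | [2,4,6-tris(methoxymethoxy)phenyl]lithium, formed in the flask, not isolated | [Li]c1c(OCOC)cc(OCOC)cc1OCOC | intermediate
10 | dichloro[2,4,6-tris(methoxymethoxy)phenyl]cerium, formed in the flask, not isolated | COCOc1cc(OCOC)c([Ce](Cl)Cl)c(OCOC)c1 | intermediate
11 | 2-[3-bromo-4-methoxy-5-(methoxymethoxy)phenyl]-1-[2,4,6-tris(methoxymethoxy)phenyl]ethan-1-ol, racemic | COCOc1cc(OCOC)c(C(O)Cc2cc(Br)c(OC)c(OCOC)c2)c(OCOC)c1 | intermediate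
12 | 2-[3-bromo-4-methoxy-5-(methoxymethoxy)phenyl]-1-[2,4,6-tris(methoxymethoxy)phenyl]ethan-1-one | COCOc1cc(OCOC)c(C(=O)Cc2cc(Br)c(OC)c(OCOC)c2)c(OCOC)c1 | intermediate
13 | 2-[3-bromo-4-methoxy-5-(methoxymethoxy)phenyl]-2-diazo-1-[2,4,6-tris(methoxymethoxy)phenyl]ethan-1-one | COCOc1cc(OCOC)c(C(=O)C(=[N+]=[N-])c2cc(Br)c(OC)c(OCOC)c2)c(OCOC)c1 | intermediate
14 | 3-[3-bromo-4-methoxy-5-(methoxymethoxy)phenyl]-2-methoxy-5,7-bis(methoxymethoxy)chroman-4-one, cis/trans mixture of racemates | COC1Oc2cc(OCOC)cc(OCOC)c2C(=O)C1c1cc(Br)c(OC)c(OCOC)c1 | intermediate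
15 | 3-(3-bromo-5-hydroxy-4-methoxyphenyl)-5,7-dihydroxy-4H-chromen-4-one | COc1c(O)cc(-c2coc3cc(O)cc(O)c3c2=O)cc1Br | intermediate
16 | 2-methylbut-3-en-2-ol | C=CC(C)(C)O | starting material
17 | 5,7-dihydroxy-3-{3-hydroxy-5-[(E)-3-hydroxy-3-methylbut-1-en-1-yl]-4-methoxyphenyl}-4H-chromen-4-one | COc1c(O)cc(-c2coc3cc(O)cc(O)c3c2=O)cc1/C=C/C(C)(C)O | target

**Step count**

Total: 12 steps. Longest linear sequence: 11 steps (1 → 17 through steps 1–5 and 7–12); the ring-A branch adds step 6.

**Steps most likely to fail**

1. Step 10 (new method). The carbene may be diverted before it reaches the OCH2O C–H bond, either by bonding to the aryl ether oxygen with subsequent 1,2-migration of the methoxymethyl group or by Wolff rearrangement. The fallback uses known chemistry, sets out from ketone 12 and returns at isoflavone 15. HCl in MeOH at 50 °C removes all four MOM groups of 12 to give 2-(3-bromo-5-hydroxy-4-methoxyphenyl)-1-(2,4,6-trihydroxyphenyl)ethan-1-one F1. Treatment of this with BF3·OEt2, DMF and MsCl at 70 °C formylates the activated methylene and closes ring C with loss of dimethylamine, the classical deoxybenzoin route to isoflavones, which tolerates free phenols. This gives 15, and the route resumes at step 12. In this detour C2 comes from DMF.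

2. Step 7 (with the fragile aldehyde from steps 4–5). Enolisation or self-aldolisation of the arylacetaldehyde under the basic aryl-metal reagent, or incomplete transmetalation followed by bromine–lithium exchange, would erode the coupling. The fallback reverses the polarity, sets out from aldehyde 4 and arene 8, and returns at alcohol 11. NaBH4 in MeOH reduces 4 to [3-bromo-4-methoxy-5-(methoxymethoxy)phenyl]methanol F2. MsCl, LiCl and 2,4,6-collidine in DMF convert it into 1-bromo-5-(chloromethyl)-2-methoxy-3-(methoxymethoxy)benzene F3. Zinc dust with LiCl in THF inserts into the benzylic chloride only, giving [3-bromo-4-methoxy-5-(methoxymethoxy)benzyl]zinc chloride F4. In parallel, aryllithium 9 (from 8 and n-BuLi) is quenched with DMF to give 2,4,6-tris(methoxymethoxy)benzaldehyde F5. Addition of the benzylic zinc reagent to this aldehyde, accelerated by MgCl2, delivers 11, and the route resumes at step 8. Steps 4 and 5 are bypassed.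

3. Step 12. Binding of palladium by phenoxide or by the 5-hydroxy-4-keto chelate, together with slow oxidative addition into the electron-rich, ortho-substituted aryl bromide, may stall the catalyst or lead to protodebromination. The fallback masks the phenols, sets out from 15 and returns at target 17. Ac2O in pyridine gives 3-(3-acetoxy-5-bromo-4-methoxyphenyl)-4-oxo-4H-chromene-5,7-diyl diacetate F6. The Heck coupling with 16 under the conditions of step 12 then gives 3-{3-acetoxy-5-[(E)-3-hydroxy-3-methylbut-1-en-1-yl]-4-methoxyphenyl}-4-oxo-4H-chromene-5,7-diyl diacetate F7. K2CO3 in MeOH at 0 °C removes the three acetates to give 17.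

**Further compounds**

F1 | step 10 | 2-(3-bromo-5-hydroxy-4-methoxyphenyl)-1-(2,4,6-trihydroxyphenyl)ethan-1-one | COc1c(O)cc(CC(=O)c2c(O)cc(O)cc2O)cc1Br
F2 | step 7 | [3-bromo-4-methoxy-5-(methoxymethoxy)phenyl]methanol | COCOc1cc(CO)cc(Br)c1OC
F3 | step 7 | 1-bromo-5-(chloromethyl)-2-methoxy-3-(methoxymethoxy)benzene | COCOc1cc(CCl)cc(Br)c1OC
F4 | step 7 | [3-bromo-4-methoxy-5-(methoxymethoxy)benzyl]zinc chloride | COCOc1cc(C[Zn]Cl)cc(Br)c1OC
F5 | step 7 | 2,4,6-tris(methoxymethoxy)benzaldehyde | COCOc1cc(OCOC)c(C=O)c(OCOC)c1
F6 | step 12 | 3-(3-acetoxy-5-bromo-4-methoxyphenyl)-4-oxo-4H-chromene-5,7-diyl diacetate | COc1c(OC(C)=O)cc(-c2coc3cc(OC(C)=O)cc(OC(C)=O)c3c2=O)cc1Br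
F7 | step 12 | 3-{3-acetoxy-5-[(E)-3-hydroxy-3-methylbut-1-en-1-yl]-4-methoxyphenyl}-4-oxo-4H-chromene-5,7-diyl diacetate | COc1c(OC(C)=O)cc(-c2coc3cc(OC(C)=O)cc(OC(C)=O)c3c2=O)cc1/C=C/C(C)(C)O
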